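**Retrosynthetic overview**
1. Target 20 ⇐ 19 ⇐ 18 ⇐ 15: acetylation, hydroxyl-directed epoxidation of the E-olefin between the two carbinols, selective angeloylation of a cyclodecadienediol.
2. 15 ⇐ 14: ring expansion by decarboxylative Grob-type fragmentation of a trans-decalin epoxy carboxylate; cleaving the ring-fusion bond gives the ten-membered ring, both E-olefins and the free allylic C–O.
3. 14 ⇐ 13 ⇐ 12 ⇐ 10: Shi epoxidation (kinetic resolution), then deconjugation and reduction of an octalone.
4. 10 ⇐ 8 ⇐ 6 ⇐ 3: Wichterle annulation, ester alkylation with 1,3-dichlorobut-2-ene, Mukaiyama–Michael addition to piperitone.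
5. Ring order: ring B (cyclohexenone 1), then ring A (decalin 10), then the ten-membered carbocycle (15), oxirane last (19).

Assumption: 1,3-dichlorobut-2-ene is used as the commercial E/Z mixture; compounds 3 and 6–12 are racemic and drawn as the enantiomer that is carried on after the resolution in step 6.

Step 1
Reactants: 1 3-methylcyclohex-2-en-1-one; 2 2-iodopropane
Product: 3 rac-3-methyl-6-(propan-2-yl)cyclohex-2-en-1-one (piperitone)
Conditions: LiN(i-Pr)2, THF, −78 °C; then 2, DMPU, −78 to −20 °C
Reagents that add atoms: none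
Why: Kinetic deprotonation at the alpha-prime CH2 and enolate alkylation install the isopropyl group; the new centre is racemic and is equilibrated in step 4, so its configuration does not matter here.

Step 2
Reactants: 3 piperitone; 4 methyl acetate
Product: 6 rac-methyl 2-[(1R)-3-{[tert-butyl(dimethyl)silyl]oxy}-1-methyl-4-(propan-2-yl)cyclohex-2-en-1-yl]acetate (both epimers at C4), via ketene silyl acetal 5 (not isolated)
Conditions: 4, LiN(i-Pr)2, THF, −78 °C; t-BuMe2SiCl, DMPU (crude 5 freed of LiCl and amine); then 3, Tf2NH (3 mol%), CH2Cl2, −78 °C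
Reagents that add atoms: tert-butyldimethylsilyl chloride, CC(C)(C)[Si](C)(C)Cl
Why: Silyl-triflimide-catalysed Mukaiyama–Michael addition puts the acetate unit on the beta,beta-disubstituted enone carbon and leaves the ketone masked as a regiodefined silyl enol ether; the quaternary centre forms as a racemate (resolved in step 6).

Step 3
Reactants: 6 silyl enol ether ester; 7 1,3-dichlorobut-2-ene
Product: 8 rac-methyl 5-chloro-2-[(1S)-3-{[tert-butyl(dimethyl)silyl]oxy}-1-methyl-4-(propan-2-yl)cyclohex-2-en-1-yl]hex-4-enoate (mixture of epimers and E/Z isomers)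
Conditions: LiN(i-Pr)2, THF, −78 °C; then 7, NaI (10 mol%), DMPU, −78 to 0 °C
Reagents that add atoms: none
Why: Ester enolate alkylation at the allylic chloride of the Wichterle reagent, whose vinyl chloride is a masked methyl ketone; the silyl enol ether keeps the ketone out of play and the new ester alpha-centre is equilibrated in step 5.

Step 4
Reactants: 8 chloro ester
Product: 10 rac-methyl (1S,6R,8aR)-4,8a-dimethyl-5-oxo-6-(propan-2-yl)-1,2,3,5,6,7,8,8a-octahydronaphthalene-1-carboxylate, via diketo ester 9 (not isolated)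
Conditions: 90% H2SO4, 0 °C to rt; then crude 9, TsOH, benzene, reflux (Dean–Stark)
Reagents that add atoms: none
Why: Wichterle annulation, in which acid hydrolyses the vinyl chloride and the silyl enol ether and acid-catalysed aldol cyclodehydration closes ring A to the conjugated octalone (the bridged ketol is reversible and cannot dehydrate); under these equilibrating conditions the isopropyl group settles pseudo-equatorial, cis to the angular methyl.

Step 5
Reactants: 10 octalone
Product: 12 rac-methyl (1S,4aR,5S,6R,8aS)-5-hydroxy-4,8a-dimethyl-6-(propan-2-yl)-1,2,4a,5,6,7,8,8a-octahydronaphthalene-1-carboxylate, via deconjugated ketone 11 (not isolated)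
Conditions: KOt-Bu (5 equiv), t-BuOH–THF, 25 °C; inverse quench into 10% aq. AcOH, 0 °C; then crude 11, NaBH4, CeCl3·7H2O, MeOH, −40 °C
Reagents that add atoms: none
Why: Ringold-type deconjugation followed by Luche reduction: the extended dienolate (in which the ester centre equilibrates to equatorial) is protonated kinetically at the alpha carbon on the face opposite the angular methyl to give the trans-fused beta,gamma-enone, and hydride then attacks the same open alpha face to give the axial 5-hydroxyl cis to the isopropyl group.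

Step 6
Reactants: 12 racemic homoallylic alcohol
Product: 13 methyl (1S,3S,4R,4aR,5S,6R,8aS)-3,4-epoxy-5-hydroxy-4,8a-dimethyl-6-(propan-2-yl)decahydronaphthalene-1-carboxylate
Conditions: L-fructose-derived Shi ketone (mirror image of 1,2:4,5-di-O-isopropylidene-β-D-erythro-2,3-hexodiulo-2,6-pyranose, 0.3 equiv), KHSO5 (0.7 equiv), K2CO3, Bu4NHSO4, MeCN–CH2(OMe)2 / aq. Na2B4O7 buffer, 0 °C, to about 50% conversion
Reagents that add atoms: potassium peroxymonosulfate KHSO5, [K+].[O-]S(=O)(=O)OO
Why: Shi epoxidation used as a kinetic resolution of a racemic 1,6-disubstituted cyclohexene: for the wanted enantiomer the catalyst-preferred spiro approach (predicted for the L-fructose-derived ketone) coincides with the open alpha face anti to the angular methyl and gives the (3S,4R)-epoxide, while the mismatched antipode stays as olefin and is removed (yield capped at 50%).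

Step 7
Reactants: 13 epoxy hydroxy ester
Product: 15 (1S,2E,4S,6E,10R)-3,7-dimethyl-10-(propan-2-yl)cyclodeca-2,6-diene-1,4-diol, via potassium carboxylate 14 (not isolated)
Conditions: KOSiMe3 (1.1 equiv), THF, 45 °C; then 18-crown-6, CF3CH2OH (5 equiv), toluene, 65 °C
Reagents that add atoms: none
Why: Proposed new method: decarboxylative Grob-type 1,4-fragmentation with an epoxide nucleofuge, in which the equatorial C1 carboxylate (lost as CO2) and the tertiary C4–O epoxide bond (hydrogen-bond activated by CF3CH2OH) are both antiperiplanar to the C4a–C8a fusion bond of the trans-decalin, so that a seven-centre electron shift cleaves that bond, forms both E-trisubstituted olefins stereospecifically and releases the C3 oxygen as the allylic alkoxide while the three carbinol and isopropyl stereocentres are untouched; the closest known reactions are the Marshall boronate fragmentation of decalin sulfonates, the Grob fragmentation and Eschenmoser's decarboxylative double fragmentation.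

Step 8
Reactants: 15 dienediol; 16 (2Z)-2-methylbut-2-enoic acid (angelic acid)
Product: 18 (1S,2E,4S,5R,8E)-4-hydroxy-2,8-dimethyl-5-(propan-2-yl)cyclodeca-2,8-dien-1-yl (2Z)-2-methylbut-2-enoate, via mixed anhydride 17 (not isolated)
Conditions: 16, 2,4,6-trichlorobenzoyl chloride, Et3N, toluene, 25 °C; then 15, 45 °C (no DMAP)
Reagents that add atoms: none
Why: Yamaguchi esterification through the mixed anhydride (DMAP-free and mild, so the angelate is not isomerised to tiglate) acylates the less hindered allylic hydroxyl next to the methyl-bearing olefin carbon, while the hydroxyl flanked by the isopropyl-bearing carbon stays free.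

Step 9
Reactants: 18 mono-angelate
Product: 19 (1R,2S,3R,6E,9S,10R)-2-hydroxy-6,10-dimethyl-3-(propan-2-yl)-11-oxabicyclo[8.1.0]undec-6-en-9-yl (2Z)-2-methylbut-2-enoate
Conditions: VO(acac)2 (5 mol%), t-BuOOH (1.5 equiv), CH2Cl2, 0 to 25 °C
Reagents that add atoms: tert-butyl hydroperoxide, CC(C)(C)OO
Why: Hydroxyl-directed vanadium-catalysed epoxidation (Sharpless–Michaelson type) reacts only at the allylic olefin; 1,3-allylic strain with the cis methyl holds the carbinol C–H in the olefin plane, so oxygen is delivered on the peripheral face syn to the hydroxyl and sets the threo (1R,10R) epoxide.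

Step 10
Reactants: 19 epoxy alcohol
Product: 20 (1R,2S,3R,6E,9S,10R)-2-(acetyloxy)-6,10-dimethyl-3-(propan-2-yl)-11-oxabicyclo[8.1.0]undec-6-en-9-yl (2Z)-2-methylbut-2-enoate (CNP0180504.1)
Conditions: Ac2O, DMAP (cat.), pyridine, 25 °C
Reagents that add atoms: acetic anhydride, CC(=O)OC(C)=O
Why: DMAP-catalysed acetylation of the remaining hindered secondary alcohol; no stereocentre is touched and no base strong enough for Payne rearrangement is present.

**Compound list**
1 | 3-methylcyclohex-2-en-1-one | CC1=CC(=O)CCC1 | starting material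
2 | 2-iodopropane | CC(C)I | starting material
3 | rac-3-methyl-6-(propan-2-yl)cyclohex-2-en-1-one (piperitone) | CC1=CC(=O)C(C(C)C)CC1 | intermediate
4 | methyl acetate | COC(C)=O | starting material
5 | tert-butyl[(1-methoxyethenyl)oxy]dimethylsilane | C=C(OC)O[Si](C)(C)C(C)(C)C | intermediate
6 | rac-methyl 2-[(1R)-3-{[tert-butyl(dimethyl)silyl]oxy}-1-methyl-4-(propan-2-yl)cyclohex-2-en-1-yl]acetate (both epimers at C4) | COC(=O)C[C@]1(C)C=C(O[Si](C)(C)C(C)(C)C)C(C(C)C)CC1 | intermediate
7 | 1,3-dichlorobut-2-ene (E/Z mixture) | CC(Cl)=CCCl | starting material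
8 | rac-methyl 5-chloro-2-[(1S)-3-{[tert-butyl(dimethyl)silyl]oxy}-1-methyl-4-(propan-2-yl)cyclohex-2-en-1-yl]hex-4-enoate (epimer and E/Z mixture) | COC(=O)C(CC=C(C)Cl)[C@]1(C)C=C(O[Si](C)(C)C(C)(C)C)C(C(C)C)CC1 | intermediate
9 | rac-methyl 2-[(1S)-1-methyl-3-oxo-4-(propan-2-yl)cyclohexyl]-5-oxohexanoate (epimer mixture) | COC(=O)C(CCC(C)=O)[C@]1(C)CC(=O)C(C(C)C)CC1 | intermediate
10 | rac-methyl (1S,6R,8aR)-4,8a-dimethyl-5-oxo-6-(propan-2-yl)-1,2,3,5,6,7,8,8a-octahydronaphthalene-1-carboxylate | COC(=O)[C@H]1CCC(C)=C2C(=O)[C@@H](C(C)C)CC[C@@]21C | intermediate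
11 | rac-methyl (1S,4aR,6R,8aS)-4,8a-dimethyl-5-oxo-6-(propan-2-yl)-1,2,4a,5,6,7,8,8a-octahydronaphthalene-1-carboxylate | COC(=O)[C@H]1CC=C(C)[C@H]2C(=O)[C@@H](C(C)C)CC[C@@]21C | intermediate
12 | rac-methyl (1S,4aR,5S,6R,8aS)-5-hydroxy-4,8a-dimethyl-6-(propan-2-yl)-1,2,4a,5,6,7,8,8a-octahydronaphthalene-1-carboxylate | COC(=O)[C@H]1CC=C(C)[C@H]2[C@@H](O)[C@@H](C(C)C)CC[C@@]21C | intermediate
13 | methyl (1S,3S,4R,4aR,5S,6R,8aS)-3,4-epoxy-5-hydroxy-4,8a-dimethyl-6-(propan-2-yl)decahydronaphthalene-1-carboxylate | COC(=O)[C@H]1C[C@@H]2O[C@]2(C)[C@H]3[C@@H](O)[C@@H](C(C)C)CC[C@@]31C | intermediate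
14 | potassium (1S,3S,4R,4aR,5S,6R,8aS)-3,4-epoxy-5-hydroxy-4,8a-dimethyl-6-(propan-2-yl)decahydronaphthalene-1-carboxylate | [K+].[O-]C(=O)[C@H]1C[C@@H]2O[C@]2(C)[C@H]3[C@@H](O)[C@@H](C(C)C)CC[C@@]31C | intermediate
15 | (1S,2E,4S,6E,10R)-3,7-dimethyl-10-(propan-2-yl)cyclodeca-2,6-diene-1,4-diol | O[C@H]1C/C=C(\C)CC[C@H](C(C)C)[C@H](O)/C=C1\C | intermediate
16 | (2Z)-2-methylbut-2-enoic acid (angelic acid) | C/C=C(/C)C(=O)O | starting material
17 | (2Z)-2-methylbut-2-enoic 2,4,6-trichlorobenzoic anhydride | C/C=C(/C)C(=O)OC(=O)c1c(Cl)cc(Cl)cc1Cl | intermediate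
18 | (1S,2E,4S,5R,8E)-4-hydroxy-2,8-dimethyl-5-(propan-2-yl)cyclodeca-2,8-dien-1-yl (2Z)-2-methylbut-2-enoate | C/C=C(/C)C(=O)O[C@H]1C/C=C(\C)CC[C@H](C(C)C)[C@H](O)/C=C1\C | intermediate
19 | (1R,2S,3R,6E,9S,10R)-2-hydroxy-6,10-dimethyl-3-(propan-2-yl)-11-oxabicyclo[8.1.0]undec-6-en-9-yl (2Z)-2-methylbut-2-enoate | C/C=C(/C)C(=O)O[C@H]1C/C=C(\C)CC[C@H](C(C)C)[C@H](O)[C@H]2O[C@]12C | intermediate
20 | (1R,2S,3R,6E,9S,10R)-2-(acetyloxy)-6,10-dimethyl-3-(propan-2-yl)-11-oxabicyclo[8.1.0]undec-6-en-9-yl (2Z)-2-methylbut-2-enoate | C/C=C(/C)C(=O)O[C@H]1C/C=C(\C)CC[C@H](C(C)C)[C@H](OC(C)=O)[C@H]2O[C@]12C | target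

**Step count**
Total steps: 10. Longest linear sequence: 10 (from 1).

**Three steps most likely to fail**

Step 7 (the proposed new fragmentation). The carboxylate may be too weak an electrofuge, or the epoxide may open by other paths. The fallback uses boron as the electrofuge, as in the Marshall fragmentation. It sets out from 14: after acidification, N-hydroxyphthalimide and N,N'-diisopropylcarbodiimide give the redox-active N-(acyloxy)phthalimide F4. Decarboxylative borylation (B2pin2, Cu(acac)2, LiOH·H2O, MgCl2) gives the equatorial pinacol boronate F5. NaOMe in MeOH–THF at 50 °C forms the borate, which undergoes the boron-ate 1,4-fragmentation with the same antiperiplanar geometry, and the route is rejoined at 15.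

Step 6 (kinetic resolution). The selectivity factor of the Shi epoxidation on this decalin may be too low. The fallback replaces it by a classical resolution and sets out from 12: m-CPBA (NaHCO3, CH2Cl2, 0 °C) epoxidises both enantiomers on the alpha face, giving 13 together with its mirror image, the ent-epoxy ester F1. LiOH (THF–H2O) gives the racemic epoxy hydroxy acid F2. Crystallisation with 1-phenylethylamine (one enantiomer, as required to bring down the wanted acid) gives the diastereomerically pure ammonium salt F3. Aqueous KOH and extraction of the amine give 14, where the route is rejoined.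

Step 8 (regioselective angeloylation). The two allylic hydroxyls of 15 may not be differentiated well enough. The fallback protects the hindered one before the ring expansion and sets out from 13: Et3SiOTf and 2,6-lutidine give the triethylsilyl ether F6. The conditions of step 7 convert it into the mono-silylated dienol F7, in which only the hydroxyl next to the methyl-bearing olefin is free. Yamaguchi esterification with 16 gives the silylated angelate F8, and HF·pyridine removes the silyl group to rejoin the route at 18.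

**Further compounds**
F1 | step 6 | methyl (1R,3R,4S,4aS,5R,6S,8aR)-3,4-epoxy-5-hydroxy-4,8a-dimethyl-6-(propan-2-yl)decahydronaphthalene-1-carboxylate (mirror image of 13) | COC(=O)[C@@H]1C[C@H]2O[C@@]2(C)[C@@H]3[C@H](O)[C@H](C(C)C)CC[C@]31C
F2 | step 6 | (1S,3S,4R,4aR,5S,6R,8aS)-3,4-epoxy-5-hydroxy-4,8a-dimethyl-6-(propan-2-yl)decahydronaphthalene-1-carboxylic acid (formed as the racemate) | OC(=O)[C@H]1C[C@@H]2O[C@]2(C)[C@H]3[C@@H](O)[C@@H](C(C)C)CC[C@@]31C
F3 | step 6 | 1-phenylethylammonium (1S,3S,4R,4aR,5S,6R,8aS)-3,4-epoxy-5-hydroxy-4,8a-dimethyl-6-(propan-2-yl)decahydronaphthalene-1-carboxylate (the SMILES omits the configuration of the amine) | CC([NH3+])c1ccccc1.[O-]C(=O)[C@H]1C[C@@H]2O[C@]2(C)[C@H]3[C@@H](O)[C@@H](C(C)C)CC[C@@]31C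
F4 | step 7 | 1,3-dioxoisoindolin-2-yl (1S,3S,4R,4aR,5S,6R,8aS)-3,4-epoxy-5-hydroxy-4,8a-dimethyl-6-(propan-2-yl)decahydronaphthalene-1-carboxylate | O=C(ON1C(=O)c2ccccc2C1=O)[C@H]1C[C@@H]2O[C@]2(C)[C@H]3[C@@H](O)[C@@H](C(C)C)CC[C@@]31C
F5 | step 7 | pinacol boronate of 13 with equatorial 4,4,5,5-tetramethyl-1,3,2-dioxaborolan-2-yl in place of the methoxycarbonyl group | CC1(C)OB(OC1(C)C)[C@H]1C[C@@H]2O[C@]2(C)[C@H]3[C@@H](O)[C@@H](C(C)C)CC[C@@]31C
F6 | step 8 | methyl (1S,3S,4R,4aR,5S,6R,8aS)-3,4-epoxy-4,8a-dimethyl-6-(propan-2-yl)-5-[(triethylsilyl)oxy]decahydronaphthalene-1-carboxylate | COC(=O)[C@H]1C[C@@H]2O[C@]2(C)[C@H]3[C@@H](O[Si](CC)(CC)CC)[C@@H](C(C)C)CC[C@@]31C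
F7 | step 8 | (1S,2E,4S,5R,8E)-2,8-dimethyl-5-(propan-2-yl)-4-[(triethylsilyl)oxy]cyclodeca-2,8-dien-1-ol | O[C@H]1C/C=C(\C)CC[C@H](C(C)C)[C@H](O[Si](CC)(CC)CC)/C=C1\C
F8 | step 8 | (1S,2E,4S,5R,8E)-2,8-dimethyl-5-(propan-2-yl)-4-[(triethylsilyl)oxy]cyclodeca-2,8-dien-1-yl (2Z)-2-methylbut-2-enoate | C/C=C(/C)C(=O)O[C@H]1C/C=C(\C)CC[C@H](C(C)C)[C@H](O[Si](CC)(CC)CC)/C=C1\C
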